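**Retrosynthetic overview**
- The strategy rests on the ether oxygen: it sits on C2 of the 4-methoxy-6-heptyl ring, ortho to that ring's C1 carboxyl group, and on C4 of the 3-hydroxy-5-heptyl ring, para to that ring's carboxyl carbon. This 2-aryloxybenzoic acid pattern is what an O-to-O aryl shift (Smiles rearrangement) of an ortho-hydroxy depside leaves behind.
- The depside is cut at its ester bond into a 2-hydroxy-4-methoxy acid (acyl half) and a 4-hydroxy benzyl benzoate with its 2-OH benzylated (phenol half).
- Both halves come from one resorcylate, methyl 6-heptyl-2,4-dihydroxybenzoate. Its ring is closed first as a cyclohexane-1,3-dione (Michael–Claisen annulation of an enone with dimethyl malonate) and then aromatized. The only later ring is the transient six-membered spiro dioxinone of the rearrangement.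
- Hydrogenolysis of the benzyl ester and benzyl ether finishes the synthesis.

Key step: step 11

Remark: the target is achiral; dione 6 is carried on as its mixture of stereoisomers and enol tautomers, because both sp3 centres disappear on aromatization.

**Route**

Step 1
Reactants: 1 octanal; 2 1-(triphenylphosphoranylidene)propan-2-one
Product: 3 (E)-undec-3-en-2-one
Conditions: THF, reflux
Reagents that add atoms: none
Why: Wittig olefination with a ketone-stabilized ylide should give the enone with the E double bond, as is usual for stabilized ylides and aliphatic aldehydes.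

Step 2
Reactants: 3 (E)-undec-3-en-2-one; 4 dimethyl malonate
Product: 6 methyl 6-heptyl-2,4-dioxocyclohexane-1-carboxylate, via Michael adduct 5 (not isolated)
Conditions: NaOMe, MeOH, reflux; then aq HCl, 0 °C
Reagents that add atoms: none
Why: Michael addition of sodiomalonate to the enone β-carbon followed by intramolecular Claisen (Dieckmann-type) attack of the methyl ketone enolate on one malonate ester should close the six-membered ring, driven by the stabilized 1,3-dione enolate; the C1 and C6 centres are uncontrolled and irrelevant.

Step 3
Reactants: 6 methyl 6-heptyl-2,4-dioxocyclohexane-1-carboxylate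
Product: 8 methyl 6-heptyl-2,4-dihydroxybenzoate, via bromo dione 7 (not isolated)
Conditions: Br2 (1.0 equiv), DMF, 0 °C, then 80 °C
Reagents that add atoms: none
Why: Bromination–dehydrobromination aromatization of a cyclohexane-1,3-dione: the enol is brominated between the two carbonyls, and vinylogous loss of HBr from the bis-enol followed by tautomerization should give the resorcylate and erase both sp3 centres.

Step 4
Reactants: 8 methyl 6-heptyl-2,4-dihydroxybenzoate
Product: 9 methyl 6-heptyl-2-hydroxy-4-methoxybenzoate
Conditions: MeI (1.05 equiv), K2CO3 (1.1 equiv), acetone, rt to 50 °C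
Reagents that add atoms: iodomethane, CI
Why: Williamson O-methylation should take place only at the 4-OH, because the 2-OH is hydrogen-bonded to the ester carbonyl and is both less acidic and less nucleophilic.

Step 5
Reactants: 9 methyl 6-heptyl-2-hydroxy-4-methoxybenzoate
Product: 10 6-heptyl-2-hydroxy-4-methoxybenzoic acid
Conditions: KOH, DMSO/H2O, 80 °C; then cold 1 M HCl
Reagents that add atoms: potassium hydroxide, [K+].[OH-]
Why: Saponification of the hindered 2,6-disubstituted ester needs poorly solvated hydroxide in aqueous DMSO, and cold acidification should keep the salicylic acid from decarboxylating.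

Step 6
Reactants: 8 methyl 6-heptyl-2,4-dihydroxybenzoate
Product: 11 methyl 6-heptyl-2-hydroxy-4-(methoxymethoxy)benzoate
Conditions: MOMCl (1.1 equiv), iPr2NEt, CH2Cl2, 0 °C
Reagents that add atoms: chloromethyl methyl ether, COCCl
Why: Alkylation with MOMCl and an amine base should again select the free 4-OH over the chelated 2-OH, giving an acetal that survives the basic steps that follow.

Step 7
Reactants: 11 methyl 6-heptyl-2-hydroxy-4-(methoxymethoxy)benzoate
Product: 12 6-heptyl-2-hydroxy-4-(methoxymethoxy)benzoic acid
Conditions: KOH, DMSO/H2O, 70 °C; then cold 1 M HCl to pH 3–4, rapid extraction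
Reagents that add atoms: potassium hydroxide, [K+].[OH-]
Why: Saponification as in step 5; the MOM ether is inert to base and should tolerate a brief, cold, mildly acidic work-up.

Step 8
Reactants: 12 6-heptyl-2-hydroxy-4-(methoxymethoxy)benzoic acid
Product: 13 benzyl 2-(benzyloxy)-6-heptyl-4-(methoxymethoxy)benzoate
Conditions: BnBr (2.3 equiv), K2CO3, DMF, 50–60 °C
Reagents that add atoms: benzyl bromide, BrCc1ccccc1
Why: Carboxylate alkylation followed by Williamson etherification of the remaining 2-OH in a dipolar aprotic solvent should install both benzyl groups in one operation.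

Step 9
Reactants: 13 benzyl 2-(benzyloxy)-6-heptyl-4-(methoxymethoxy)benzoate
Product: 14 benzyl 2-(benzyloxy)-6-heptyl-4-hydroxybenzoate
Conditions: 3 M aq HCl, THF, 50 °C
Reagents that add atoms: none
Why: Acid-catalysed acetal hydrolysis should free the 4-OH, while the benzyl ether and the sterically shielded benzyl ester are stable to dilute aqueous acid.

Step 10
Reactants: 10 6-heptyl-2-hydroxy-4-methoxybenzoic acid; 14 benzyl 2-(benzyloxy)-6-heptyl-4-hydroxybenzoate
Product: 16 3-(benzyloxy)-4-(benzyloxycarbonyl)-5-heptylphenyl 6-heptyl-2-hydroxy-4-methoxybenzoate, via mixed trifluoroacetic anhydride 15 (not isolated)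
Conditions: (CF3CO)2O, toluene, 0 °C to rt; then aq NaHCO3 wash
Reagents that add atoms: none
Why: Mixed-anhydride esterification: the electron-rich, 2,6-disubstituted acid is activated as its trifluoroacetic mixed anhydride (readily ionizing to the acylium ion) and should acylate the only free phenol of 14, while the chelated, hindered 2-OH of 10 does not compete.

Step 11
Reactants: 16 3-(benzyloxy)-4-(benzyloxycarbonyl)-5-heptylphenyl 6-heptyl-2-hydroxy-4-methoxybenzoate
Product: 18 2-[3-(benzyloxy)-4-(benzyloxycarbonyl)-5-heptylphenoxy]-6-heptyl-4-methoxybenzoic acid, via spiro Meisenheimer adduct 17 (not isolated)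
Conditions: K2CO3 (anhydrous, 3 equiv), dry DMSO, rt to 40 °C, N2; then cold 1 M HCl
Reagents that add atoms: none
Why: Carbonate removes the proton of the only free phenol (the 2-OH of the acyl ring), and the phenoxide adds to the ipso carbon that carries the ester oxygen on the other ring, giving spiro 1,3-benzodioxin-4-one σ-adduct 17 with its negative charge delocalized into the para benzyl ester. Collapse of 17 breaks the acyl O–aryl bond, so the aryl group moves from the ester oxygen to the phenol oxygen and the carboxylate is released ortho to the new diaryl ether. The closest known reaction type is the Smiles rearrangement of ortho-hydroxy depsides to 2-aryloxybenzoic acids with carbonate in DMSO. The only ring closed is the transient six-membered dioxinone of 17, formed in a 6-exo-trig mode and opened again in the same step, and the spiro carbon is lost on collapse, so no ring and no stereocentre are carried into 18. The step needs ipso substitution to win over ester cleavage or acyl transfer; this is secured by the single free phenoxide held next to the ipso carbon, para-ester activation of that carbon, the 2-O-benzyl group that keeps the migrating ring neutral, and a dry non-nucleophilic base. Formation of the weakly basic carboxylate should make the shift irreversible.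

Step 12
Reactants: 18 2-[3-(benzyloxy)-4-(benzyloxycarbonyl)-5-heptylphenoxy]-6-heptyl-4-methoxybenzoic acid
Product: 19 2-(4-carboxy-5-heptyl-3-hydroxyphenoxy)-6-heptyl-4-methoxybenzoic acid (target)
Conditions: H2 (1 atm), 10% Pd/C, EtOAc, rt
Reagents that add atoms: none
Why: Catalytic hydrogenolysis should cleave the benzyl ester and the benzyl ether under neutral conditions, leaving the diaryl ether, the methyl ether and both acid groups untouched.

**Compound list**
1 | octanal | CCCCCCCC=O | starting material
2 | 1-(triphenylphosphoranylidene)propan-2-one | CC(=O)C=P(c1ccccc1)(c1ccccc1)c1ccccc1 | starting material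
3 | (E)-undec-3-en-2-one | CCCCCCC/C=C/C(C)=O | intermediate
4 | dimethyl malonate | COC(=O)CC(=O)OC | starting material
5 | dimethyl 2-(2-oxoundecan-4-yl)propanedioate (Michael adduct, not isolated) | CCCCCCCC(CC(C)=O)C(C(=O)OC)C(=O)OC | intermediate
6 | methyl 6-heptyl-2,4-dioxocyclohexane-1-carboxylate (stereoisomer and enol mixture) | CCCCCCCC1CC(=O)CC(=O)C1C(=O)OC | intermediate
7 | methyl 3-bromo-6-heptyl-2,4-dioxocyclohexane-1-carboxylate (not isolated) | CCCCCCCC1CC(=O)C(Br)C(=O)C1C(=O)OC | intermediate
8 | methyl 6-heptyl-2,4-dihydroxybenzoate | CCCCCCCc1cc(O)cc(O)c1C(=O)OC | intermediate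
9 | methyl 6-heptyl-2-hydroxy-4-methoxybenzoate | CCCCCCCc1cc(OC)cc(O)c1C(=O)OC | intermediate
10 | 6-heptyl-2-hydroxy-4-methoxybenzoic acid | CCCCCCCc1cc(OC)cc(O)c1C(=O)O | intermediate
11 | methyl 6-heptyl-2-hydroxy-4-(methoxymethoxy)benzoate | CCCCCCCc1cc(OCOC)cc(O)c1C(=O)OC | intermediate
12 | 6-heptyl-2-hydroxy-4-(methoxymethoxy)benzoic acid | CCCCCCCc1cc(OCOC)cc(O)c1C(=O)O | intermediate
13 | benzyl 2-(benzyloxy)-6-heptyl-4-(methoxymethoxy)benzoate | CCCCCCCc1cc(OCOC)cc(OCc2ccccc2)c1C(=O)OCc1ccccc1 | intermediate
14 | benzyl 2-(benzyloxy)-6-heptyl-4-hydroxybenzoate | CCCCCCCc1cc(O)cc(OCc2ccccc2)c1C(=O)OCc1ccccc1 | intermediate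
15 | 6-heptyl-2-hydroxy-4-methoxybenzoic trifluoroacetic anhydride (not isolated) | CCCCCCCc1cc(OC)cc(O)c1C(=O)OC(=O)C(F)(F)F | intermediate
16 | 3-(benzyloxy)-4-(benzyloxycarbonyl)-5-heptylphenyl 6-heptyl-2-hydroxy-4-methoxybenzoate (depside) | CCCCCCCc1cc(OC)cc(O)c1C(=O)Oc1cc(CCCCCCC)c(C(=O)OCc2ccccc2)c(OCc2ccccc2)c1 | intermediate
17 | potassium salt of the spiro 1,3-benzodioxin-4-one Meisenheimer adduct, charge on the para benzyl ester (not isolated) | CCCCCCCc1cc(OC)cc2OC3(C=C(CCCCCCC)C(=C([O-])OCc4ccccc4)C(OCc4ccccc4)=C3)OC(=O)c12.[K+] | intermediate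
18 | 2-[3-(benzyloxy)-4-(benzyloxycarbonyl)-5-heptylphenoxy]-6-heptyl-4-methoxybenzoic acid | CCCCCCCc1cc(Oc2cc(OC)cc(CCCCCCC)c2C(=O)O)cc(OCc2ccccc2)c1C(=O)OCc1ccccc1 | intermediate
19 | 2-(4-carboxy-5-heptyl-3-hydroxyphenoxy)-6-heptyl-4-methoxybenzoic acid (CNP0377121.0) | CCCCCCCc1cc(Oc2cc(OC)cc(CCCCCCC)c2C(=O)O)cc(O)c1C(=O)O | target

**Step count**
Total: 12 steps. Longest linear sequence: 10 steps (steps 1, 2, 3, 6, 7, 8, 9, 10, 11, 12); the acyl half joins after steps 4 and 5.

**Steps most likely to fail, with fallbacks**

Step 11 (Smiles rearrangement). The benzyl ester para to the ipso carbon is flanked by the benzyloxy and heptyl groups and may be twisted out of conjugation. Formation of the σ-adduct could then be slow, and ester cleavage by traces of hydroxide or intermolecular acyl transfer could take over. The fallback forms the diaryl ether by palladium-catalysed C–O coupling; it sets out from 10 and 14 and comes back at 19. Acid 10 would be alkylated at the carboxylate only (BnBr, KHCO3, DMF, rt) to give benzyl 6-heptyl-2-hydroxy-4-methoxybenzoate F1. Phenol 14 would be converted (Tf2O, pyridine, CH2Cl2, 0 °C) into benzyl 2-(benzyloxy)-6-heptyl-4-(trifluoromethylsulfonyloxy)benzoate F2, an unhindered aryl triflate activated by its para ester. Coupling of F1 with F2 (Pd(OAc)2, 2-di-tert-butylphosphino-2',4',6'-triisopropylbiphenyl, K3PO4, toluene, 100 °C) should give benzyl 2-[3-(benzyloxy)-4-(benzyloxycarbonyl)-5-heptylphenoxy]-6-heptyl-4-methoxybenzoate F3. Hydrogenolysis of all three benzyl groups (H2, 10% Pd/C, EtOAc) would deliver 19 directly.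

Step 3 (aromatization). The resorcylate formed is more electron-rich than the dione and may consume bromine on its own ring, leaving mixtures of ring-brominated arenes and unoxidized dione; prolonged heating with HBr could also cause ester loss. The fallback sets out from 6 and comes back at 8. Dione 6 would be treated with excess Br2 (3 equiv, AcOH or DMF, rt to 60 °C) to push aromatization and nuclear bromination to completion, giving methyl 3,5-dibromo-6-heptyl-2,4-dihydroxybenzoate F4 as a single compound. Reductive debromination (H2, 10% Pd/C, NaOAc, MeOH, rt) should then return 8.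

Step 10 (depside esterification). The activated hydroxy acid may acylate its own phenol to form oligomers, or lose CO2 in the trifluoroacetic acid that is generated, faster than it acylates the weakly nucleophilic para-ester phenol 14. The fallback sets out from 10 and comes back at 16. Acid 10 would be masked and activated at once as its acetonide (acetone, (CF3CO)2O, CF3CO2H, 0 °C to rt), giving 5-heptyl-7-methoxy-2,2-dimethyl-4H-1,3-benzodioxin-4-one F5. Opening of F5 by the sodium phenoxide of 14 (NaH, THF/DMF, 0 °C to rt) releases acetone and should give the 2-phenoxide of 16, which is protonated on work-up to 16 or carried on in DMSO into step 11.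

**Further compounds**
F1 | step 11 | benzyl 6-heptyl-2-hydroxy-4-methoxybenzoate | CCCCCCCc1cc(OC)cc(O)c1C(=O)OCc1ccccc1
F2 | step 11 | benzyl 2-(benzyloxy)-6-heptyl-4-(trifluoromethylsulfonyloxy)benzoate | CCCCCCCc1cc(OS(=O)(=O)C(F)(F)F)cc(OCc2ccccc2)c1C(=O)OCc1ccccc1
F3 | step 11 | benzyl 2-[3-(benzyloxy)-4-(benzyloxycarbonyl)-5-heptylphenoxy]-6-heptyl-4-methoxybenzoate | CCCCCCCc1cc(Oc2cc(OC)cc(CCCCCCC)c2C(=O)OCc2ccccc2)cc(OCc2ccccc2)c1C(=O)OCc1ccccc1
F4 | step 3 | methyl 3,5-dibromo-6-heptyl-2,4-dihydroxybenzoate | CCCCCCCc1c(Br)c(O)c(Br)c(O)c1C(=O)OC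
F5 | step 10 | 5-heptyl-7-methoxy-2,2-dimethyl-4H-1,3-benzodioxin-4-one | CCCCCCCc1cc(OC)cc2OC(C)(C)OC(=O)c12
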